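Compound numbers (1–21) are those of the steps and the compound list below. Atom labels follow the target: oxolane O1, C2 (catechol ring), C3, C4, C5; C7 is the carbinol carbon on C4 and C9 the hydroxymethyl carbon on C3.

## Analysis of the target

The target 21 is a single oxolane. It carries a 3,4-dihydroxyphenyl group on C2, a hydroxymethyl group (C9) on C3 and an α-hydroxy-guaiacylmethyl group (C7) on C4; C5 is an unsubstituted CH2. There are four stereocentres, C2 (S), C3 (R), C4 (R) and C7 (R). On the ring the C2 aryl group and the C3 hydroxymethyl group are trans, while the C3 hydroxymethyl group and the C4 side chain are cis. The 3,4-cis pair is the more crowded arrangement and cannot be reached by equilibration. The exocyclic C7 centre lies outside the ring, so a reduction of a C7 ketone would depend on an uncertain facial bias from C4. The sensitive groups are the free catechol (oxidised under basic or peroxidic conditions), the p-hydroxybenzylic alcohol at C7 and the benzylic ether C2–O1 (both ionise under acid and are prone to hydrogenolysis). The difficulty is therefore three contiguous ring centres with a cis pair, an independent carbinol centre, and phenols that can only be freed at the very end under mild conditions. The strategy rests on one feature: the oxygen on C7 and the carbon C9 are 1,4-related (O–C7–C4–C3–C9) and cis across C3–C4. One silicon atom can therefore join them in a six-membered 1-oxa-2-silacyclohexane fused to the oxolane, which means the C7 oxygen can deliver C9 to C3 of a C3=C4 alkene.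

## Retrosynthetic reasoning

21 from 20. The three aryl O–Si bonds are cut last. Silyl protection is kept to the end because its removal needs neither acid nor hydrogen, both of which threaten the C7 carbinol and the C2–O1 bond. The forward step only has to free three phenols without oxidising the catechol.

20 from 19. The C9–OH bond and the O–H of the C7 carbinol are traced back to a C9–Si bond and a C7–O–Si bond in one ring. Oxidative cleavage of the carbon–silicon bond unveils both hydroxyl groups at once and changes no stereocentre. The forward step must oxidise at silicon while the aryl silyl ethers stay in place.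

19 from 16. The C3–C9 bond and the C4–H bond are cut. This is the only carbon–carbon bond to the ring that can be formed intramolecularly from the C7 oxygen, and cutting it turns C3 and C4 into the two carbons of a planar alkene. Two of the four stereocentres disappear from the precursor, and the remaining two (C2, C7) are simple carbinol centres. The forward reaction has to close the six-membered ring rather than the five-membered one, add to C3 anti to the C2 aryl group, and place hydrogen on C4 so that the ring fusion is cis.

16 from 14 and 15. The Si–O bond is cut. This leaves a free allylic alcohol and the commercial chlorosilane; the silylation is done immediately before the cyclisation because the tether does not survive other chemistry.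

14 from 13. The C3=C4 double bond is cut by a metathesis transform. Both alkene carbons then belong to two allyl units already joined through O1, so the ring closure is a five-membered ring-closing metathesis that creates no stereocentre.

13 from 12, and 12 from 8 and 10. The C4–C7 bond is cut between an alkenyl nucleophile and an aromatic aldehyde. Making this bond after the ether linkage exists means that the C7 hydroxyl group never needs a protecting group. The remote C2 centre cannot control C7, so the coupling is accepted as unselective and the C7 epimers are then differentiated by a reagent-controlled epoxidative kinetic resolution, which removes the unwanted epimer.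

8 from 5 and 6. The O1–C5 bond is cut. The alkoxide of a secondary benzylic alcohol attacks a primary allylic carbon, so the C2 stereocentre is not involved in the bond formation.

5 from 4, and 4 from 2 and 3. The C2–C3 bond is cut between an aldehyde and a vinyl nucleophile; the racemic carbinol is resolved enzymatically to give the (S)-alcohol.

2 from 1, and 10 from 9. Only phenol protection remains, which leads back to the two commercial hydroxybenzaldehydes.

## Alternatives that were turned down

Alternative 1: The oxolane is cut at C2–C3 and C4–C5 at once, into a C2–O1–C5 carbonyl ylide and a C3=C4 dipolarophile that is the alkene of the butenolide A2, whose carbonyl carbon is C9 and whose γ-carbon is C7. In the forward step CsF removes silicon and chloride from the α-chloro ether A3, and the ylide adds across A2 to give the cis-fused furofuranone A1. In its favour, the step is very convergent: one operation makes the ring, two C–C bonds and three stereocentres, and the lactone ties C9 and C7 cis across C3–C4 in the same way the silicon tether does. Against it, the ylide must approach A2 anti to its γ-aryl group, so the guaiacyl group ends up exo, whereas the target corresponds to the endo arrangement. A1 is thus the C7 epimer of the lactone that is needed, and the correction would be an inversion at an ionisation-prone p-oxygenated benzylic centre. In addition, the unsymmetrical ylide has no strong regiochemical preference for joining its aryl-bearing terminus to the α-carbon, and A3 is a hydrolytically fragile, easily ionised species. This alternative is shorter than the chosen route, which is a real advantage; what the chosen route offers in its place is that C7 enters the key step with the correct configuration and serves as the anchor of the tether.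

Alternative 2: The bonds C4–C7 and C3–C9 are cut, leading back to a [2+2] cycloaddition between an aryl ketene (C7 and C9) and the C3=C4 alkene of the enantiopure dihydrofuran A5, followed by oxygen insertion between C9 and C7. In the forward step the acid chloride A6 with Et3N generates the ketene, which adds to A5 on the face anti to the C2 aryl group and places its aryl substituent endo, giving the cyclobutanone A4. A Baeyer–Villiger oxidation with migration of the electron-rich benzylic carbon would then give the lactone A7. In its favour, the route is short, needs only one resolved carbinol, and the usual endo preference of the larger ketene substituent matches the crowded C7 configuration without a second resolution; on both points it is stronger than the chosen route. Against it, monoaryl ketenes dimerise readily and add poorly to unstrained, unactivated 1,2-disubstituted alkenes. Nothing in A5 decides which alkene carbon bonds to the ketene carbonyl carbon, so regioisomers are expected. The endo benzylic centre of A4 is α to a ketone and can drift to the exo epimer under the basic conditions. In the chosen route the regiochemistry is fixed by where the tether is attached and by ring size, and C7 is not epimerisable.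

Alternative 3: Only the C2–C3 bond is cut, as the insertion of a carbenoid at C3 into the benzylic C2–H bond of a benzyl ether that hangs from C4 of a lactone. In the forward step Rh2(OAc)4 decomposes the diazo lactone A8, and 1,5-insertion into the ether-activated benzylic C–H bond closes the oxolane to give the furofuranone A7. In its favour, this is the most favourable kind of C–H insertion, the cis ring fusion is enforced, the C2 aryl group should take the convex position (2,3-trans), and A7 already carries all four centres in the right relation. It also avoids tin, which is an advantage over the chosen route. Against it, the stereochemical problem is only moved into A8: a γ-aryl lactone with the aryl group cis to the neighbouring CH2O arm (the less stable arrangement) has to be made as a single enantiomer and then diazotised, which costs many steps before the key step. The carbenoid also has competing paths: 1,2-hydride shift from C4 to give a butenolide, oxonium ylide formation at the ether oxygen, and cyclopropanation of the electron-rich arenes. The chosen route needs only two simple carbinol centres in its precursor, and these are set by resolution.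

Key step: step 10

Remark on assignments: the sense of the lipase acylation (step 3) and of the titanium tartrate epoxidation (step 7) is taken from the established empirical rules for these reactions; both would be confirmed by Mosher ester analysis.

## Route

Step 1
Reactants: 1 3,4-dihydroxybenzaldehyde
Product: 2 3,4-bis(triisopropylsilyloxy)benzaldehyde
Conditions: TIPSCl (2.4 equiv), imidazole, DMF, rt → 40 °C
Reagents that add atoms: triisopropylsilyl chloride, CC(C)[Si](Cl)(C(C)C)C(C)C
Why: Imidazole-promoted silylation of phenols; the triisopropylsilyl group is chosen because aryl TIPS ethers should tolerate the later alkoxide, chromium, peroxide and radical conditions better than smaller silyl ethers and still fall to fluoride at the end.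

Step 2
Reactants: 2 3,4-bis(triisopropylsilyloxy)benzaldehyde; 3 vinylmagnesium bromide
Product: 4 rac-1-[3,4-bis(triisopropylsilyloxy)phenyl]prop-2-en-1-ol
Conditions: CH2=CHMgBr, THF, −78 → 0 °C; aq NH4Cl
Reagents that add atoms: none
Why: 1,2-Addition of a vinyl Grignard reagent to an aromatic aldehyde; it brings in the carbon that becomes C3 and creates C2 as a racemate, which is resolved in step 3.

Step 3
Reactants: 4 rac-1-[3,4-bis(triisopropylsilyloxy)phenyl]prop-2-en-1-ol
Product: 5 (1S)-1-[3,4-bis(triisopropylsilyloxy)phenyl]prop-2-en-1-ol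
Conditions: Novozym 435 (immobilised Candida antarctica lipase B), vinyl acetate, MTBE, 30 °C, stopped near half conversion; chromatography
Reagents that add atoms: none
Why: Lipase-catalysed kinetic resolution by irreversible transesterification: with aryl as the large and vinyl as the medium substituent the enzyme should acylate the (R)-enantiomer, so the unreacted alcohol is the (S)-enantiomer 5, which carries the C2 configuration of the target and is separated from the (R)-acetate.

Step 4
Reactants: 5 (1S)-1-[3,4-bis(triisopropylsilyloxy)phenyl]prop-2-en-1-ol; 6 2,3-dibromoprop-1-ene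
Product: 8 4-[(1S)-1-(2-bromoprop-2-en-1-yloxy)prop-2-en-1-yl]-1,2-bis(triisopropylsilyloxy)benzene, via sodium alkoxide 7 (not isolated)
Conditions: NaH, THF, 0 °C; then 6, Bu4NI (cat.), 0 °C → rt
Reagents that add atoms: none
Why: Williamson etherification: the alkoxide 7 displaces the allylic bromide of 6 while the vinylic bromide stays inert, so the O1–C5 bond is formed without touching the C2–O bond and the (S) configuration is kept; THF at low temperature is used because alkoxides in dipolar aprotic solvents strip aryl silyl ethers.

Step 5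
Reactants: 9 vanillin (4-hydroxy-3-methoxybenzaldehyde)
Product: 10 3-methoxy-4-(triisopropylsilyloxy)benzaldehyde
Conditions: TIPSCl (1.2 equiv), imidazole, DMF, rt
Reagents that add atoms: triisopropylsilyl chloride, CC(C)[Si](Cl)(C(C)C)C(C)C
Why: Phenol silylation as in step 1; it gives the guaiacyl ring the same fluoride-labile protection as the catechol ring.

Step 6
Reactants: 8 4-[(1S)-1-(2-bromoprop-2-en-1-yloxy)prop-2-en-1-yl]-1,2-bis(triisopropylsilyloxy)benzene; 10 3-methoxy-4-(triisopropylsilyloxy)benzaldehyde
Product: 12 2-({[(1S)-1-[3,4-bis(triisopropylsilyloxy)phenyl]prop-2-en-1-yl]oxy}methyl)-1-[3-methoxy-4-(triisopropylsilyloxy)phenyl]prop-2-en-1-ol as a mixture of the two C7 epimers, via alkenylchromium dichloride 11 (not isolated)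
Conditions: CrCl2 (4 equiv), NiCl2 (2 mol%), DMF, rt; aq work-up
Reagents that add atoms: none
Why: Nozaki–Hiyama–Kishi coupling: zerovalent nickel inserts into the alkenyl C–Br bond and transmetalation to chromium gives the trivalent alkenylchromium species 11, which adds to the aldehyde only; the reagent is not basic, so the acidic C2–H and the aryl silyl ethers are safe. The remote C2 centre is not expected to bias the new C7 centre, so both epimers should form and are differentiated in step 7.

Step 7
Reactants: 12 2-({[(1S)-1-[3,4-bis(triisopropylsilyloxy)phenyl]prop-2-en-1-yl]oxy}methyl)-1-[3-methoxy-4-(triisopropylsilyloxy)phenyl]prop-2-en-1-ol (both C7 epimers)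
Product: 13 (1S)-2-({[(1S)-1-[3,4-bis(triisopropylsilyloxy)phenyl]prop-2-en-1-yl]oxy}methyl)-1-[3-methoxy-4-(triisopropylsilyloxy)phenyl]prop-2-en-1-ol
Conditions: Ti(OiPr)4 (0.2 equiv), D-(−)-DIPT (0.24 equiv), TBHP (0.6 equiv), 4 Å MS, CH2Cl2, −20 °C; chromatography
Reagents that add atoms: none
Why: Sharpless kinetic resolution applied to a pair of epimers: the complex formed from Ti(OiPr)4 and D-(−)-DIPT should epoxidise the 1,1-disubstituted allylic alcohol of the (7R)-epimer much faster (the mirror image of the known preference of the L-(+)-tartrate catalyst), so the (7S)-epimer 13 is recovered and separated from the polar epoxy alcohol. The isolated vinyl group is not an allylic alcohol and is not epoxidised.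

Step 8
Reactants: 13 (1S)-2-({[(1S)-1-[3,4-bis(triisopropylsilyloxy)phenyl]prop-2-en-1-yl]oxy}methyl)-1-[3-methoxy-4-(triisopropylsilyloxy)phenyl]prop-2-en-1-ol
Product: 14 (S)-[(5S)-5-[3,4-bis(triisopropylsilyloxy)phenyl]-2,5-dihydrofuran-3-yl][3-methoxy-4-(triisopropylsilyloxy)phenyl]methanol
Conditions: second-generation Grubbs catalyst (H2IMes)(PCy3)Cl2Ru=CHPh (5 mol%), 1,4-benzoquinone (10 mol%), CH2Cl2 (0.01 M), 40 °C
Reagents that add atoms: none
Why: Ring-closing metathesis of a monosubstituted with a 1,1-disubstituted alkene closes the 2,5-dihydrofuran and forms the trisubstituted C3=C4 bond with loss of ethene; free allylic hydroxyl groups are tolerated, benzoquinone suppresses Ru–H isomerisation, and neither stereocentre takes part.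

Step 9
Reactants: 14 (S)-[(5S)-5-[3,4-bis(triisopropylsilyloxy)phenyl]-2,5-dihydrofuran-3-yl][3-methoxy-4-(triisopropylsilyloxy)phenyl]methanol; 15 (bromomethyl)chlorodimethylsilane
Product: 16 (bromomethyl){(S)-[(5S)-5-[3,4-bis(triisopropylsilyloxy)phenyl]-2,5-dihydrofuran-3-yl][3-methoxy-4-(triisopropylsilyloxy)phenyl]methoxy}dimethylsilane
Conditions: 15 (1.3 equiv), Et3N, DMAP (cat.), CH2Cl2, 0 °C; rapid filtration through Et3N-deactivated silica, used at once
Reagents that add atoms: none
Why: O-Silylation of the secondary alcohol with a chlorosilane and an amine base places the radical precursor on the C7 oxygen; only the O–H bond reacts, so C7 keeps its configuration.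

Step 10
Reactants: 16 (bromomethyl){(S)-[(5S)-5-[3,4-bis(triisopropylsilyloxy)phenyl]-2,5-dihydrofuran-3-yl][3-methoxy-4-(triisopropylsilyloxy)phenyl]methoxy}dimethylsilane
Product: 19 (1R,2R,6S,7S)-7-[3,4-bis(triisopropylsilyloxy)phenyl]-2-[3-methoxy-4-(triisopropylsilyloxy)phenyl]-4,4-dimethyl-3,8-dioxa-4-silabicyclo[4.3.0]nonane, via silylmethyl radical 17 (not isolated), via ring-fusion C4 radical 18 (not isolated)
Conditions: Bu3SnH (1.3 equiv), AIBN (0.1 equiv), PhH (0.01 M), 80 °C, syringe-pump addition of the stannane
Reagents that add atoms: none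
Why: Bromine abstraction from 16 by Bu3Sn• gives the α-silylmethyl radical 17, which the C7–O–Si tether holds over the alkene. Radical 17 adds to C3 in a 6-endo-trig closure that forms the C3–C9 bond and the 1-oxa-2-silacyclohexane ring; the 5-exo mode would have to attack the fully substituted C4 and is retarded, while the long Si–C and Si–O bonds make the endo transition state easy to reach. The closest known reaction type is the stannane-mediated cyclisation of (bromomethyl)dimethylsilyl ethers of allylic alcohols that carry a substituent on the proximal alkene carbon, which closes 6-endo and gives 1,4-diols after oxidation. The C3 centre is set by approach anti to the C2 aryl group (2,3-trans), and in the chair-like transition state for this approach the C7 aryl group is pseudo-equatorial, so the resident C7 centre reinforces the ring substituent. The tertiary radical 18 then takes hydrogen from Bu3SnH on the face opposite the new C3–C9 bond, the convex face of the bicycle, which gives the cis ring fusion and with it the C4 centre and the 3,4-cis relationship. C7 is not touched; its descriptor changes from S to R only because C4 becomes sp3. The step needs 6-endo over 5-exo closure, face selectivity at C3, face selectivity of hydrogen transfer at C4 and cyclisation ahead of direct reduction; these rest on the substitution at C4, the C2 aryl group, the shape of the bicyclic radical and slow addition of the stannane at high dilution.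

Step 11
Reactants: 19 (1R,2R,6S,7S)-7-[3,4-bis(triisopropylsilyloxy)phenyl]-2-[3-methoxy-4-(triisopropylsilyloxy)phenyl]-4,4-dimethyl-3,8-dioxa-4-silabicyclo[4.3.0]nonane
Product: 20 (R)-[(3R,4R,5S)-5-[3,4-bis(triisopropylsilyloxy)phenyl]-4-(hydroxymethyl)oxolan-3-yl][3-methoxy-4-(triisopropylsilyloxy)phenyl]methanol
Conditions: 30% H2O2, KHCO3, THF/MeOH (1:1), rt → 40 °C
Reagents that add atoms: hydrogen peroxide, OO
Why: Tamao oxidation of an alkoxy(alkyl)silane: hydroperoxide adds to silicon, the C9–Si bond migrates to oxygen and hydrolysis releases the C9 and C7 hydroxyl groups, with no stereocentre involved. Fluoride is left out and only bicarbonate is used so that the aryl TIPS ethers, and with them the masked catechol, should survive the oxidant.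

Step 12
Reactants: 20 (R)-[(3R,4R,5S)-5-[3,4-bis(triisopropylsilyloxy)phenyl]-4-(hydroxymethyl)oxolan-3-yl][3-methoxy-4-(triisopropylsilyloxy)phenyl]methanol
Product: 21 4-[(2S,3R,4R)-4-[(R)-hydroxy(4-hydroxy-3-methoxyphenyl)methyl]-3-(hydroxymethyl)oxolan-2-yl]benzene-1,2-diol
Conditions: Bu4NF (3.3 equiv), AcOH (3.3 equiv), THF, 0 °C, under argon
Reagents that add atoms: none
Why: Fluoride cleaves the three aryl Si–O bonds, phenoxide being a good leaving group on silicon; buffering with acetic acid and exclusion of air keep the p-hydroxybenzylic alcohol from quinone methide formation and the catechol from oxidation.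

## Compound list

1 | 3,4-dihydroxybenzaldehyde | O=Cc1ccc(O)c(O)c1 | starting material
2 | 3,4-bis(triisopropylsilyloxy)benzaldehyde | O=Cc1ccc(O[Si](C(C)C)(C(C)C)C(C)C)c(O[Si](C(C)C)(C(C)C)C(C)C)c1 | intermediate
3 | vinylmagnesium bromide | C=C[Mg]Br | starting material
4 | rac-1-[3,4-bis(triisopropylsilyloxy)phenyl]prop-2-en-1-ol | C=CC(O)c1ccc(O[Si](C(C)C)(C(C)C)C(C)C)c(O[Si](C(C)C)(C(C)C)C(C)C)c1 | intermediate
5 | (1S)-1-[3,4-bis(triisopropylsilyloxy)phenyl]prop-2-en-1-ol | C=C[C@H](O)c1ccc(O[Si](C(C)C)(C(C)C)C(C)C)c(O[Si](C(C)C)(C(C)C)C(C)C)c1 | intermediate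
6 | 2,3-dibromoprop-1-ene | C=C(Br)CBr | starting material
7 | sodium (1S)-1-[3,4-bis(triisopropylsilyloxy)phenyl]prop-2-en-1-olate (not isolated) | [Na+].C=C[C@H]([O-])c1ccc(O[Si](C(C)C)(C(C)C)C(C)C)c(O[Si](C(C)C)(C(C)C)C(C)C)c1 | intermediate
8 | 4-[(1S)-1-(2-bromoprop-2-en-1-yloxy)prop-2-en-1-yl]-1,2-bis(triisopropylsilyloxy)benzene | C=C[C@H](OCC(Br)=C)c1ccc(O[Si](C(C)C)(C(C)C)C(C)C)c(O[Si](C(C)C)(C(C)C)C(C)C)c1 | intermediate
9 | vanillin (4-hydroxy-3-methoxybenzaldehyde) | COc1cc(C=O)ccc1O | starting material
10 | 3-methoxy-4-(triisopropylsilyloxy)benzaldehyde | COc1cc(C=O)ccc1O[Si](C(C)C)(C(C)C)C(C)C | intermediate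
11 | dichloro[3-{[(1S)-1-[3,4-bis(triisopropylsilyloxy)phenyl]prop-2-en-1-yl]oxy}prop-1-en-2-yl]chromium, trivalent chromium (not isolated) | C=C[C@H](OCC(=C)[Cr](Cl)Cl)c1ccc(O[Si](C(C)C)(C(C)C)C(C)C)c(O[Si](C(C)C)(C(C)C)C(C)C)c1 | intermediate
12 | 2-({[(1S)-1-[3,4-bis(triisopropylsilyloxy)phenyl]prop-2-en-1-yl]oxy}methyl)-1-[3-methoxy-4-(triisopropylsilyloxy)phenyl]prop-2-en-1-ol, mixture of the two C7 epimers | C=C[C@H](OCC(=C)C(O)c1ccc(O[Si](C(C)C)(C(C)C)C(C)C)c(OC)c1)c1ccc(O[Si](C(C)C)(C(C)C)C(C)C)c(O[Si](C(C)C)(C(C)C)C(C)C)c1 | intermediate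
13 | (1S)-2-({[(1S)-1-[3,4-bis(triisopropylsilyloxy)phenyl]prop-2-en-1-yl]oxy}methyl)-1-[3-methoxy-4-(triisopropylsilyloxy)phenyl]prop-2-en-1-ol | C=C[C@H](OCC(=C)[C@@H](O)c1ccc(O[Si](C(C)C)(C(C)C)C(C)C)c(OC)c1)c1ccc(O[Si](C(C)C)(C(C)C)C(C)C)c(O[Si](C(C)C)(C(C)C)C(C)C)c1 | intermediate
14 | (S)-[(5S)-5-[3,4-bis(triisopropylsilyloxy)phenyl]-2,5-dihydrofuran-3-yl][3-methoxy-4-(triisopropylsilyloxy)phenyl]methanol | O[C@@H](c1ccc(O[Si](C(C)C)(C(C)C)C(C)C)c(OC)c1)C1=C[C@@H](c2ccc(O[Si](C(C)C)(C(C)C)C(C)C)c(O[Si](C(C)C)(C(C)C)C(C)C)c2)OC1 | intermediate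
15 | (bromomethyl)chlorodimethylsilane | BrC[Si](C)(C)Cl | starting material
16 | (bromomethyl){(S)-[(5S)-5-[3,4-bis(triisopropylsilyloxy)phenyl]-2,5-dihydrofuran-3-yl][3-methoxy-4-(triisopropylsilyloxy)phenyl]methoxy}dimethylsilane | BrC[Si](C)(C)O[C@@H](c1ccc(O[Si](C(C)C)(C(C)C)C(C)C)c(OC)c1)C1=C[C@@H](c2ccc(O[Si](C(C)C)(C(C)C)C(C)C)c(O[Si](C(C)C)(C(C)C)C(C)C)c2)OC1 | intermediate
17 | α-silylmethyl radical formed from 16 by loss of bromine (not isolated) | [CH2][Si](C)(C)O[C@@H](c1ccc(O[Si](C(C)C)(C(C)C)C(C)C)c(OC)c1)C1=C[C@@H](c2ccc(O[Si](C(C)C)(C(C)C)C(C)C)c(O[Si](C(C)C)(C(C)C)C(C)C)c2)OC1 | intermediate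
18 | bicyclic tertiary radical at the ring-fusion carbon C4 after C3–C9 bond formation (not isolated) | C[Si]1(C)O[C@@H](c2ccc(O[Si](C(C)C)(C(C)C)C(C)C)c(OC)c2)[C]2CO[C@H](c3ccc(O[Si](C(C)C)(C(C)C)C(C)C)c(O[Si](C(C)C)(C(C)C)C(C)C)c3)[C@H]2C1 | intermediate
19 | (1R,2R,6S,7S)-7-[3,4-bis(triisopropylsilyloxy)phenyl]-2-[3-methoxy-4-(triisopropylsilyloxy)phenyl]-4,4-dimethyl-3,8-dioxa-4-silabicyclo[4.3.0]nonane (cis-fused) | C[Si]1(C)O[C@@H](c2ccc(O[Si](C(C)C)(C(C)C)C(C)C)c(OC)c2)[C@H]2CO[C@H](c3ccc(O[Si](C(C)C)(C(C)C)C(C)C)c(O[Si](C(C)C)(C(C)C)C(C)C)c3)[C@H]2C1 | intermediate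
20 | (R)-[(3R,4R,5S)-5-[3,4-bis(triisopropylsilyloxy)phenyl]-4-(hydroxymethyl)oxolan-3-yl][3-methoxy-4-(triisopropylsilyloxy)phenyl]methanol | COc1cc([C@H](O)[C@H]2CO[C@H](c3ccc(O[Si](C(C)C)(C(C)C)C(C)C)c(O[Si](C(C)C)(C(C)C)C(C)C)c3)[C@H]2CO)ccc1O[Si](C(C)C)(C(C)C)C(C)C | intermediate
21 | 4-[(2S,3R,4R)-4-[(R)-hydroxy(4-hydroxy-3-methoxyphenyl)methyl]-3-(hydroxymethyl)oxolan-2-yl]benzene-1,2-diol | COc1cc([C@H](O)[C@H]2CO[C@H](c3ccc(O)c(O)c3)[C@H]2CO)ccc1O | target

## Step count and weak points

Total step count: 12. Longest linear sequence: 11 steps (steps 1–4 and 6–12, from 1); the branch from 9 joins at step 6.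

Step 10 (key step). The most likely failures are hydrogen transfer to radical 17 before the slower 6-endo closure onto the trisubstituted alkene, and hydrogen delivery to C4 from both faces, because the C2 aryl group lies on the face from which the hydrogen has to come. The fallback forms the C3–C9 bond by a polar route, setting out from 14 and returning at 20. Oxidation of 14 with MnO2 would give the enone [(5S)-5-[3,4-bis(triisopropylsilyloxy)phenyl]-2,5-dihydrofuran-3-yl][3-methoxy-4-(triisopropylsilyloxy)phenyl]methanone F1. Conjugate addition of (iPrO)Me2SiCH2MgCl with CuI (cat.) at −78 °C should occur at C3 anti to the C2 aryl group, and kinetic protonation of the enolate at C4 on the face away from the new C3 substituent would give the 3,4-cis ketone [(3R,4S,5S)-5-[3,4-bis(triisopropylsilyloxy)phenyl]-4-{[dimethyl(propan-2-yloxy)silyl]methyl}oxolan-3-yl][3-methoxy-4-(triisopropylsilyloxy)phenyl]methanone F2, which must be kept from base to avoid epimerisation at C4. Corey–Bakshi–Shibata reduction with the methyl oxazaborolidine (catalyst enantiomer chosen for the (7R)-alcohol) and BH3·SMe2, with the aryl group as the large substituent, is meant to set C7 by reagent control and give the carbinol (R)-[(3R,4S,5S)-5-[3,4-bis(triisopropylsilyloxy)phenyl]-4-{[dimethyl(propan-2-yloxy)silyl]methyl}oxolan-3-yl][3-methoxy-4-(triisopropylsilyloxy)phenyl]methanol F3. Tamao oxidation as in step 11 then leads to 20.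

Step 7. The most likely failures are insufficient rate difference between the two C7 epimers, and Lewis-acid ionisation of the doubly activated, electron-rich carbinol, which would scramble C7. The fallback sets C7 in the bond-forming step itself and runs from 8 and 10 directly to 13. It is a catalytic asymmetric Nozaki–Hiyama–Kishi coupling with CrCl2 (10 mol%), a chiral sulfonamide–oxazoline ligand, NiCl2 (cat.), Mn powder and Me3SiCl in MeCN, the ligand enantiomer being chosen for the (7S) product. No new compound arises (F0).

Step 11. The most likely failure is loss of aryl silyl groups under bicarbonate and hydroperoxide, followed by oxidative degradation of the liberated catechol. The fallback changes the phenol protection before the oxidation and runs from 19 to 21. Treatment of 19 with CsF and BnBr in DMF should exchange the three aryl silyl ethers for benzyl ethers in one pot and give (1R,2R,6S,7S)-7-[3,4-bis(benzyloxy)phenyl]-2-[4-(benzyloxy)-3-methoxyphenyl]-4,4-dimethyl-3,8-dioxa-4-silabicyclo[4.3.0]nonane F4; the siloxane, even if fluoride opens it to a fluorosilane, stays competent for oxidation. Oxidation with 30% H2O2, KF and KHCO3 in THF/MeOH would give (R)-[(3R,4R,5S)-5-[3,4-bis(benzyloxy)phenyl]-4-(hydroxymethyl)oxolan-3-yl][4-(benzyloxy)-3-methoxyphenyl]methanol F5. Brief hydrogenolysis (H2, Pd/C, EtOAc, rt, closely monitored to spare the benzylic C7–O and C2–O bonds) leads to 21.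

Step 4. The most likely failure is transfer of a silyl group from a phenolic oxygen to the alkoxide during a slow alkylation, which would scramble or remove the protection. The fallback makes the C2–O1 bond and the C2 stereocentre together by catalysis; it sets out from 2, returns at 8, and bypasses steps 2–4. Horner–Wadsworth–Emmons olefination of 2 with triethyl phosphonoacetate and NaH would give ethyl (2E)-3-[3,4-bis(triisopropylsilyloxy)phenyl]prop-2-enoate F6. Reduction with iBu2AlH gives (2E)-3-[3,4-bis(triisopropylsilyloxy)phenyl]prop-2-en-1-ol F7, and methyl chloroformate with pyridine gives (2E)-3-[3,4-bis(triisopropylsilyloxy)phenyl]prop-2-en-1-yl methyl carbonate F8. Branch-selective asymmetric allylic etherification with [Ir(cod)Cl]2, a chiral phosphoramidite ligand and 2-bromoprop-2-en-1-ol as its copper alkoxide (from the lithium alkoxide and CuI) should then give 8, with the ligand enantiomer chosen for the (S) configuration.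

## Further compounds

F1 | step 10 | [(5S)-5-[3,4-bis(triisopropylsilyloxy)phenyl]-2,5-dihydrofuran-3-yl][3-methoxy-4-(triisopropylsilyloxy)phenyl]methanone | O=C(c1ccc(O[Si](C(C)C)(C(C)C)C(C)C)c(OC)c1)C1=C[C@@H](c2ccc(O[Si](C(C)C)(C(C)C)C(C)C)c(O[Si](C(C)C)(C(C)C)C(C)C)c2)OC1
F2 | step 10 | [(3R,4S,5S)-5-[3,4-bis(triisopropylsilyloxy)phenyl]-4-{[dimethyl(propan-2-yloxy)silyl]methyl}oxolan-3-yl][3-methoxy-4-(triisopropylsilyloxy)phenyl]methanone | O=C(c1ccc(O[Si](C(C)C)(C(C)C)C(C)C)c(OC)c1)[C@H]1CO[C@H](c2ccc(O[Si](C(C)C)(C(C)C)C(C)C)c(O[Si](C(C)C)(C(C)C)C(C)C)c2)[C@H]1C[Si](C)(C)OC(C)C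
F3 | step 10 | (R)-[(3R,4S,5S)-5-[3,4-bis(triisopropylsilyloxy)phenyl]-4-{[dimethyl(propan-2-yloxy)silyl]methyl}oxolan-3-yl][3-methoxy-4-(triisopropylsilyloxy)phenyl]methanol | COc1cc([C@H](O)[C@H]2CO[C@H](c3ccc(O[Si](C(C)C)(C(C)C)C(C)C)c(O[Si](C(C)C)(C(C)C)C(C)C)c3)[C@H]2C[Si](C)(C)OC(C)C)ccc1O[Si](C(C)C)(C(C)C)C(C)C
F0 | step 7 | none | none
F4 | step 11 | (1R,2R,6S,7S)-7-[3,4-bis(benzyloxy)phenyl]-2-[4-(benzyloxy)-3-methoxyphenyl]-4,4-dimethyl-3,8-dioxa-4-silabicyclo[4.3.0]nonane | C[Si]1(C)O[C@@H](c2ccc(OCc3ccccc3)c(OC)c2)[C@H]2CO[C@H](c3ccc(OCc4ccccc4)c(OCc4ccccc4)c3)[C@H]2C1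
F5 | step 11 | (R)-[(3R,4R,5S)-5-[3,4-bis(benzyloxy)phenyl]-4-(hydroxymethyl)oxolan-3-yl][4-(benzyloxy)-3-methoxyphenyl]methanol | COc1cc([C@H](O)[C@H]2CO[C@H](c3ccc(OCc4ccccc4)c(OCc4ccccc4)c3)[C@H]2CO)ccc1OCc1ccccc1
F6 | step 4 | ethyl (2E)-3-[3,4-bis(triisopropylsilyloxy)phenyl]prop-2-enoate | CCOC(=O)/C=C/c1ccc(O[Si](C(C)C)(C(C)C)C(C)C)c(O[Si](C(C)C)(C(C)C)C(C)C)c1
F7 | step 4 | (2E)-3-[3,4-bis(triisopropylsilyloxy)phenyl]prop-2-en-1-ol | OC/C=C/c1ccc(O[Si](C(C)C)(C(C)C)C(C)C)c(O[Si](C(C)C)(C(C)C)C(C)C)c1
F8 | step 4 | (2E)-3-[3,4-bis(triisopropylsilyloxy)phenyl]prop-2-en-1-yl methyl carbonate | COC(=O)OC/C=C/c1ccc(O[Si](C(C)C)(C(C)C)C(C)C)c(O[Si](C(C)C)(C(C)C)C(C)C)c1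
A1 | alternative 1 | exo,exo-3-[4-(allyloxy)-3-methoxyphenyl]-6-[3,4-bis(allyloxy)phenyl]tetrahydro-1H,3H-furo[3,4-c]furan-1-one (C7 epimer of the lactone that maps onto the target) | O=C1O[C@H](c2ccc(OCC=C)c(OC)c2)[C@H]2CO[C@H](c3ccc(OCC=C)c(OCC=C)c3)[C@@H]12
A2 | alternative 1 | (5S)-5-[4-(allyloxy)-3-methoxyphenyl]furan-2(5H)-one | O=C1C=C[C@@H](c2ccc(OCC=C)c(OC)c2)O1
A3 | alternative 1 | {[chloro(3,4-bis(allyloxy)phenyl)methoxy]methyl}trimethylsilane | C[Si](C)(C)COC(Cl)c1ccc(OCC=C)c(OCC=C)c1
A4 | alternative 2 | endo-7-[4-(tert-butyldimethylsilyloxy)-3-methoxyphenyl]-4-[3,4-bis(tert-butyldimethylsilyloxy)phenyl]-3-oxabicyclo[3.2.0]heptan-6-one | O=C1[C@@H](c2ccc(O[Si](C)(C)C(C)(C)C)c(OC)c2)[C@H]2CO[C@H](c3ccc(O[Si](C)(C)C(C)(C)C)c(O[Si](C)(C)C(C)(C)C)c3)[C@@H]12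
A5 | alternative 2 | (2S)-2-[3,4-bis(tert-butyldimethylsilyloxy)phenyl]-2,5-dihydrofuran | C1=C[C@@H](c2ccc(O[Si](C)(C)C(C)(C)C)c(O[Si](C)(C)C(C)(C)C)c2)OC1
A6 | alternative 2 | [4-(tert-butyldimethylsilyloxy)-3-methoxyphenyl]acetyl chloride | COc1cc(CC(Cl)=O)ccc1O[Si](C)(C)C(C)(C)C
A7 | alternative 3 | endo-3-[4-(tert-butyldimethylsilyloxy)-3-methoxyphenyl]-exo-6-[3,4-bis(tert-butyldimethylsilyloxy)phenyl]tetrahydro-1H,3H-furo[3,4-c]furan-1-one | O=C1O[C@@H](c2ccc(O[Si](C)(C)C(C)(C)C)c(OC)c2)[C@H]2CO[C@H](c3ccc(O[Si](C)(C)C(C)(C)C)c(O[Si](C)(C)C(C)(C)C)c3)[C@@H]12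
A8 | alternative 3 | cis-4-({[3,4-bis(tert-butyldimethylsilyloxy)phenyl]methoxy}methyl)-5-[4-(tert-butyldimethylsilyloxy)-3-methoxyphenyl]-3-diazodihydrofuran-2(3H)-one | [N-]=[N+]=C1C(=O)O[C@@H](c2ccc(O[Si](C)(C)C(C)(C)C)c(OC)c2)[C@H]1COCc1ccc(O[Si](C)(C)C(C)(C)C)c(O[Si](C)(C)C(C)(C)C)c1
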